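The methylene bridge is cut last: the ortho-quinone methide of the chromene half is trapped by the free ring CH of propionylfilicinic acid. Everything rests on the filicinic ring, a six-membered carbocycle with oxygen on alternate carbons and a CMe2 carbon between two C–O carbons. It is grown from a four-membered ring: 3-ethoxy-4,4-dimethylcyclobutenone (dimethylketene plus ethoxyacetylene) is heated with a second ethoxyacetylene. Ring opening, [2+2] addition, ring opening and 6π closure insert the two alkyne carbons, complete the 1,3,5-oxygen pattern and re-bond the carbonyl carbon to CMe2. That quaternary carbon blocks aromatisation, so the cascade ends at filicinic acid diethyl ether.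

Key step: step 2

Remark: the target is achiral. Its β-triketone ring is drawn as one of several rapidly interconverting enol tautomers, and all of them are treated as the same compound.

Step 1
Reactants: 1 isobutyryl chloride; 2 ethoxyacetylene
Product: 4 3-ethoxy-4,4-dimethylcyclobut-2-en-1-one, via dimethylketene 3 (not isolated)
Conditions: Et3N (1.2 equiv), Et2O, 0 °C to reflux
Reagents that add atoms: none
Why: Dehydrochlorination of 1 gives dimethylketene, which undergoes a ketene–alkyne [2+2] cycloaddition with the electron-rich alkyne, the nucleophilic CH terminus bonding to the ketene carbonyl carbon so that the OEt-bearing carbon ends up next to CMe2.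

Step 2
Reactants: 4 3-ethoxy-4,4-dimethylcyclobut-2-en-1-one; 2 ethoxyacetylene
Product: 8 3,5-diethoxy-6,6-dimethylcyclohexa-2,4-dien-1-one, via vinylketene 5 (not isolated), via 4-alkenylcyclobutenone 6 (not isolated), via dienylketene 7 (not isolated)
Conditions: 2 (3 equiv, added in portions), dry toluene, sealed tube, 110 °C
Reagents that add atoms: none
Why: Heat opens 4 by 4π conrotatory cleavage of the C(=O)–CMe2 bond to vinylketene 5, whose ketene C=C adds 2 in a [2+2] cycloaddition to give 6; a second 4π opening gives dienylketene 7, and a 6π disrotatory electrocyclisation joins the ketene carbon to the CMe2 terminus. This is the Danheiser annulation of a cyclobutenone with an alkynyl ether; the quaternary CMe2 carbon forbids the final enolisation to a phenol, so the cyclohexa-2,4-dienone is the end point, and the last event is the thermal reverse of the known photochemical opening of 6,6-dialkylcyclohexa-2,4-dienones to dienylketenes. The four-membered ring of 6 closes by [2+2] cycloaddition and the six-membered ring of 8 by 6π electrocyclisation, so that in sum the two alkyne carbons are inserted into the four-membered ring (four to six ring atoms). No stereocentre remains in 8, and the single one in 6 is transient and is lost on ring opening. The selectivity needed is the orientation of the [2+2] step, and it is secured by the polarity of the partners: the nucleophilic CH terminus of 2 attacks the ketene carbonyl carbon, which places the new OEt group 1,3 to the old one and gives the alternating oxygen pattern. Only the isomer of 7 with the ketene and alkenyl arms cis on the central C=C can close, but the opening of 6 is reversible, so the unproductive isomer is fed back.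

Step 3
Reactants: 8 3,5-diethoxy-6,6-dimethylcyclohexa-2,4-dien-1-one
Product: 9 filicinic acid (3,5-dihydroxy-4,4-dimethylcyclohexa-2,5-dien-1-one)
Conditions: 2 M HCl, THF, reflux
Reagents that add atoms: water, O
Why: Acid-catalysed hydrolysis of the two enol ether (vinylogous ester) units by C-protonation, addition of water and loss of ethanol should stop at the stable vinylogous acid 9, whose quaternary carbon prevents aromatisation.

Step 4
Reactants: 9 filicinic acid; 10 propanoyl chloride
Product: 11 propionylfilicinic acid (3,5-dihydroxy-4,4-dimethyl-2-propanoylcyclohexa-2,5-dien-1-one)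
Conditions: AlCl3 (3 equiv), CH2Cl2/PhNO2, 0 to 40 °C; then 1 M HCl
Reagents that add atoms: none
Why: Friedel–Crafts-type C-acylation of the enolised triketone, as practised on phloroglucinols, takes place at one of the two equivalent ring CH carbons, and the product is held as a deactivated aluminium chelate, which should stop a second acylation.

Step 5
Reactants: 12 flopropione (1-(2,4,6-trihydroxyphenyl)propan-1-one); 13 3-methylbut-2-enal
Product: 15 1-(5,7-dihydroxy-2,2-dimethyl-2H-chromen-8-yl)propan-1-one, via dienone 14 (not isolated)
Conditions: 13 (1.0 equiv), pyridine, 110 °C; chromatography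
Reagents that add atoms: none
Why: Pyridine-mediated chromenylation: Knoevenagel-type condensation of 13 at one of the two equivalent free ring carbons gives dienone 14, which closes by oxa-6π electrocyclisation on the oxygen ortho to the acyl group to give 15; closure on the para oxygen gives the 6-acyl isomer as an expected co-product, which is removed by chromatography.

Step 6
Reactants: 15 1-(5,7-dihydroxy-2,2-dimethyl-2H-chromen-8-yl)propan-1-one; 16 Eschenmoser's salt (N,N-dimethylmethyleneiminium iodide); 11 propionylfilicinic acid
Product: 19 2-[(5,7-dihydroxy-2,2-dimethyl-8-propanoyl-2H-chromen-6-yl)methyl]-3,5-dihydroxy-4,4-dimethyl-6-propanoylcyclohexa-2,5-dien-1-one (target CNP0277188.0), via Mannich base 17 (not isolated), via ortho-quinone methide 18 (not isolated)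
Conditions: 16 (1.0 equiv), Et3N (1.0 equiv), MeCN, 0 °C to rt; then 11 (1.1 equiv), 80 °C; 1 M HCl work-up
Reagents that add atoms: none
Why: Mannich reaction at C6, the only free aromatic carbon of 15, gives 17, which on warming loses dimethylamine to ortho-quinone methide 18; Michael addition of the enolate of 11 through its only free ring carbon and rearomatisation form the CH2 bridge without the homodimers that free formaldehyde would give.

Compound list
1 | isobutyryl chloride | CC(C)C(Cl)=O | starting material
2 | ethoxyacetylene | C#COCC | starting material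
3 | dimethylketene (not isolated) | CC(C)=C=O | intermediate
4 | 3-ethoxy-4,4-dimethylcyclobut-2-en-1-one | CCOC1=CC(=O)C1(C)C | intermediate
5 | vinylketene, 3-ethoxy-4-methylpenta-1,3-dien-1-one (not isolated) | O=C=CC(OCC)=C(C)C | intermediate
6 | 4-alkenylcyclobutenone, 3-ethoxy-4-(1-ethoxy-2-methylprop-1-en-1-yl)cyclobut-2-en-1-one (racemic, not isolated) | CCOC1=CC(=O)C1C(OCC)=C(C)C | intermediate
7 | dienylketene, (3E)-3,5-diethoxy-6-methylhepta-1,3,5-trien-1-one, ketene and alkenyl arms cis on C3=C4 (not isolated) | O=C=C/C(OCC)=C\C(OCC)=C(C)C | intermediate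
8 | 3,5-diethoxy-6,6-dimethylcyclohexa-2,4-dien-1-one (filicinic acid diethyl ether) | CCOC1=CC(=O)C(C)(C)C(OCC)=C1 | intermediate
9 | filicinic acid, 3,5-dihydroxy-4,4-dimethylcyclohexa-2,5-dien-1-one | O=C1C=C(O)C(C)(C)C(O)=C1 | intermediate
10 | propanoyl chloride | CCC(Cl)=O | starting material
11 | propionylfilicinic acid, 3,5-dihydroxy-4,4-dimethyl-2-propanoylcyclohexa-2,5-dien-1-one | CCC(=O)C1=C(O)C(C)(C)C(O)=CC1=O | intermediate
12 | flopropione, 1-(2,4,6-trihydroxyphenyl)propan-1-one | CCC(=O)c1c(O)cc(O)cc1O | starting material
13 | 3-methylbut-2-enal | CC(C)=CC=O | starting material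
14 | dienone, (6Z)-3,5-dihydroxy-6-(3-methylbut-2-en-1-ylidene)-2-propanoylcyclohexa-2,4-dien-1-one, side chain cis to C1=O (not isolated) | CCC(=O)C1=C(O)C=C(O)/C(=C/C=C(C)C)C1=O | intermediate
15 | 1-(5,7-dihydroxy-2,2-dimethyl-2H-chromen-8-yl)propan-1-one | CCC(=O)c1c(O)cc(O)c2C=CC(C)(C)Oc12 | intermediate
16 | Eschenmoser's salt, N,N-dimethylmethyleneiminium iodide | C=[N+](C)C.[I-] | starting material
17 | Mannich base, 1-{6-[(dimethylamino)methyl]-5,7-dihydroxy-2,2-dimethyl-2H-chromen-8-yl}propan-1-one (not isolated) | CCC(=O)c1c(O)c(CN(C)C)c(O)c2C=CC(C)(C)Oc12 | intermediate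
18 | ortho-quinone methide, 5-hydroxy-2,2-dimethyl-6-methylidene-8-propanoyl-2H-chromen-7(6H)-one (not isolated) | C=C1C(=O)C(C(=O)CC)=C2OC(C)(C)C=CC2=C1O | intermediate
19 | 2-[(5,7-dihydroxy-2,2-dimethyl-8-propanoyl-2H-chromen-6-yl)methyl]-3,5-dihydroxy-4,4-dimethyl-6-propanoylcyclohexa-2,5-dien-1-one | CCC(=O)C1=C(O)C(C)(C)C(O)=C(Cc2c(O)c3c(c(C(=O)CC)c2O)OC(C)(C)C=C3)C1=O | target

Total step count: 6. Longest linear sequence: 5 (steps 1, 2, 3, 4, 6).

Steps most likely to fail

**Step 2.**
- Risk: the electrocyclic opening of 4 must turn one methyl group inward. It may be slower than the thermal retro-ene decay of the alkynyl ether. Vinylketene 5 may also drain away through a 1,5-hydrogen shift from that methyl group.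
- Fallback: it sets out from 2 and comes back at 6, and through it at 8. The four-membered ring is built at room temperature with the alkenyl arm already in place.
- Commercial ethyl 4-methyl-3-oxopentanoate F1 is converted with triethyl orthoformate and catalytic acid into ethyl (E)-3-ethoxy-4-methylpent-2-enoate F2.
- F2 is saponified (KOH, aqueous EtOH, cold acidification) to (E)-3-ethoxy-4-methylpent-2-enoic acid F3. Oxalyl chloride then gives (E)-3-ethoxy-4-methylpent-2-enoyl chloride F4. Either alkene geometry would serve.
- Slow addition of F4 to Et3N and 2 in CH2Cl2 at room temperature should generate 5 by 1,4-dehydrochlorination and trap it at once as 6.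
- Compound 6 is now isolated and heated alone in toluene at about 80 °C. The four-to-six ring expansion 6 to 7 to 8 is then a unimolecular thermolysis of a 4-alkenylcyclobutenone with no alkyne present.

**Step 5.**
- Risk: poor regioselectivity of the oxa-6π closure, because closure on the unchelated para oxygen competes, and a second chromenylation at the remaining ring carbon.
- Fallback: it sets out from 12 and comes back at 15. The para oxygen is blocked first.
- MOMCl (1.0 equiv) and i-Pr2NEt in CH2Cl2 at 0 °C should etherify the most acidic, unchelated 4-OH to give 1-[2,6-dihydroxy-4-(methoxymethoxy)phenyl]propan-1-one F5.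
- Chromenylation of F5 with 13 in hot pyridine can then close only on an oxygen ortho to the acyl group. This should give 1-[7-hydroxy-5-(methoxymethoxy)-2,2-dimethyl-2H-chromen-8-yl]propan-1-one F6.
- Mild acid methanolysis (HCl, MeOH, 40 °C) releases 15.

**Step 6.**
- Risk: C–C bond formation at the bridge is reversible in warm basic medium (retro-Michael). The two halves may be exchanged and symmetrical dimers may build up. Compound 18 may also be consumed by self-addition.
- Fallback: it sets out from 15 and comes back at 19. The bridge carbon is brought in at the aldehyde level and is fixed by an irreversible hydride transfer at room temperature.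
- Vilsmeier–Haack formylation of 15 (POCl3, DMF, EtOAc, 0 °C to rt, aqueous hydrolysis) gives 5,7-dihydroxy-2,2-dimethyl-8-propanoyl-2H-chromene-6-carbaldehyde F7.
- F7, 11 and the Hantzsch ester are combined with catalytic L-proline in CH2Cl2 at rt. Knoevenagel condensation gives the alkylidene trione F8 (not isolated, alkene geometry undefined).
- The electron-poor C=C of F8 is reduced in the same flask to the CH2 bridge of 19. The chromene alkene is not touched.

Further compounds
F1 | step 2 | ethyl 4-methyl-3-oxopentanoate | CCOC(=O)CC(=O)C(C)C
F2 | step 2 | ethyl (E)-3-ethoxy-4-methylpent-2-enoate | CCOC(=O)/C=C(/OCC)C(C)C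
F3 | step 2 | (E)-3-ethoxy-4-methylpent-2-enoic acid | OC(=O)/C=C(/OCC)C(C)C
F4 | step 2 | (E)-3-ethoxy-4-methylpent-2-enoyl chloride | ClC(=O)/C=C(/OCC)C(C)C
F5 | step 5 | 1-[2,6-dihydroxy-4-(methoxymethoxy)phenyl]propan-1-one | CCC(=O)c1c(O)cc(OCOC)cc1O
F6 | step 5 | 1-[7-hydroxy-5-(methoxymethoxy)-2,2-dimethyl-2H-chromen-8-yl]propan-1-one | CCC(=O)c1c(O)cc(OCOC)c2C=CC(C)(C)Oc12
F7 | step 6 | 5,7-dihydroxy-2,2-dimethyl-8-propanoyl-2H-chromene-6-carbaldehyde | CCC(=O)c1c(O)c(C=O)c(O)c2C=CC(C)(C)Oc12
F8 | step 6 | alkylidene trione, 6-[(5,7-dihydroxy-2,2-dimethyl-8-propanoyl-2H-chromen-6-yl)methylidene]-3-hydroxy-4,4-dimethyl-2-propanoylcyclohex-2-ene-1,5-dione (geometry undefined) | CCC(=O)C1=C(O)C(C)(C)C(=O)C(=Cc2c(O)c3C=CC(C)(C)Oc3c(C(=O)CC)c2O)C1=O
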